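**Retrosynthetic overview**
1. Last bond: the CH(CH3)–CH2 bond between the E-alkene and the ring (C3–C2 of the side chain). It is made by a Ni/pybox stereoconvergent radical allyl–alkyl coupling of racemic allylic chloride 19 (C20) with alkylzinc 33 (C12), which joins the halves and sets the C3 methyl centre.
2. 19 comes from a Cu–NHC SN2′ alkenylation of trienyl phosphate 14, which builds the vinyl/methyl/alkenyl quaternary centre.
3. 14 comes from two Zr-catalysed alkyne methylaluminations and one Pd alkyl–alkenyl coupling (both E-trisubstituted alkenes), after a Cu-catalysed asymmetric allylic alkylation of tiglyl bromide (isopropenyl-bearing centre).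
4. 33 comes from a Johnson–Claisen rearrangement (exocyclic methylene plus trans side arm), a Shapiro hydroxymethylation, and an asymmetric conjugate methylation/enolate methylation of 2-methylcyclohexenone.
5. Rings: the single cyclohexane ring is carried in from 2-methylcyclohexenone; no ring is formed in the route.

Assumption: 1, 2, 15 (racemate) and 20 are bought as catalogue compounds; for each asymmetric catalyst the ligand antipode that gives the drawn configuration is used, to be confirmed on the first run by chiral GC/HPLC.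

**Route**

Step 1
Reactants: 1 (2E)-1-bromo-2-methylbut-2-ene (tiglyl bromide); 2 (4-bromobut-1-yn-1-yl)trimethylsilane
Product: 5 (3R)-2,3-dimethylhept-1-en-6-yne, via Grignard reagent 3 (not isolated), via silyl enyne 4 (not isolated)
Conditions: 2 (1.3 equiv), Mg, Et2O, reflux; then 1, CuBr·SMe2 (5 mol%), Taniaphos (6 mol%), CH2Cl2, −78 °C; then MeOH, K2CO3, rt
Reagents that add atoms: none
Why: Cu-catalysed asymmetric allylic alkylation (SN2′) of a 2-substituted allyl bromide with a primary alkyl Grignard reagent delivers the alkyl group to the Si face of C3 of 1, which sets the (R) centre next to the new isopropenyl group, and the alkynylsilane is then cleaved by methanolysis.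

Step 2
Reactants: 5 (3R)-2,3-dimethylhept-1-en-6-yne
Product: 7 (1E,5R)-1-iodo-2,5,6-trimethylhepta-1,6-diene, via alkenylalane 6 (not isolated)
Conditions: Me3Al (2 equiv), Cp2ZrCl2 (25 mol%), CH2Cl2, 0 °C → rt; then I2, THF, −30 → 0 °C
Reagents that add atoms: trimethylaluminium C[Al](C)C; iodine II
Why: Negishi Zr-catalysed methylalumination adds Me and Al syn to the terminal alkyne (the 1,1-disubstituted alkene is inert), and iodinolysis of the C–Al bond with retention gives the E-iodide.

Step 3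
Reactants: 7 (1E,5R)-1-iodo-2,5,6-trimethylhepta-1,6-diene; 2 (4-bromobut-1-yn-1-yl)trimethylsilane
Product: 10 (5E,9R)-6,9,10-trimethylundeca-5,10-dien-1-yne, via alkylzinc bromide 8 (not isolated), via silyl dienyne 9 (not isolated)
Conditions: 2 (1.5 equiv), Zn dust (2.5 equiv, activated with BrCH2CH2Br/TMSCl, cat.), LiCl (1.5 equiv), THF, 50 °C; then 7, Pd(PPh3)4 (3 mol%), THF, rt; then K2CO3, MeOH, rt
Reagents that add atoms: none
Why: LiCl-promoted direct zinc insertion into the primary bromide gives the homopropargylzinc bromide in one operation, the Pd-catalysed Negishi alkyl–alkenyl coupling keeps the alkene geometry of 7, and methanolysis removes the silyl group to free the alkyne for the next methylalumination.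

Step 4
Reactants: 10 (5E,9R)-6,9,10-trimethylundeca-5,10-dien-1-yne
Product: 13 (2E,6E,10R)-3,7,10,11-tetramethyldodeca-2,6,11-trien-1-ol, via alkenylalane 11 (not isolated), via lithium alanate 12 (not isolated)
Conditions: Me3Al (2 equiv), Cp2ZrCl2 (25 mol%), CH2Cl2, rt; volatiles off; n-BuLi, hexane/THF, −78 → 0 °C; (CH2O)n, rt; aq. NH4Cl
Reagents that add atoms: trimethylaluminium C[Al](C)C; formaldehyde (as paraformaldehyde) C=O
Why: A second syn methylalumination fixes the 2E alkene, and the alanate formed with n-BuLi adds to formaldehyde with retention (Negishi allylic alcohol synthesis).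

Step 5
Reactants: 13 (2E,6E,10R)-3,7,10,11-tetramethyldodeca-2,6,11-trien-1-ol
Product: 14 diethyl (2E,6E,10R)-3,7,10,11-tetramethyldodeca-2,6,11-trien-1-yl phosphate
Conditions: ClP(O)(OEt)2, pyridine, DMAP (cat.), CH2Cl2, 0 °C
Reagents that add atoms: diethyl chlorophosphate CCOP(=O)(Cl)OCC
Why: Standard O-phosphorylation of a primary allylic alcohol gives the leaving group needed for the Cu-catalysed SN2′ step.

Step 6
Reactants: 14 diethyl (2E,6E,10R)-3,7,10,11-tetramethyldodeca-2,6,11-trien-1-yl phosphate; 15 (±)-tert-butyl(but-3-yn-2-yloxy)dimethylsilane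
Product: 17 tert-butyl{[(3E,5S,8E,12R)-5-ethenyl-5,9,12,13-tetramethyltetradeca-3,8,13-trien-2-yl]oxy}dimethylsilane (both C2 epimers), via alkenylalane 16 (not isolated)
Conditions: 15 (2 equiv), DIBAL-H (2 equiv), hexanes, 55 °C, 5 h; then 14, sulfonate-bearing NHC–Ag complex (2.5 mol%), CuCl2·2H2O (5 mol%), THF, −15 °C; Rochelle salt work-up
Reagents that add atoms: none
Why: NHC–Cu-catalysed enantioselective allylic substitution with an (E)-alkenylaluminium reagent (from cis-hydroalumination of 15) transfers the alkenyl group SN2′ to the Si face of C3 of the E-phosphate, creating the vinyl/methyl/alkenyl quaternary centre (S) in a reaction type proven for such skipped dienes; the carbinol centre is racemic on purpose because step 15 erases it.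

Step 7
Reactants: 17 tert-butyl{[(3E,5S,8E,12R)-5-ethenyl-5,9,12,13-tetramethyltetradeca-3,8,13-trien-2-yl]oxy}dimethylsilane
Product: 18 (3E,5S,8E,12R)-5-ethenyl-5,9,12,13-tetramethyltetradeca-3,8,13-trien-2-ol (both C2 epimers)
Conditions: TBAF, THF, 0 °C → rt
Reagents that add atoms: none
Why: Fluoride cleavage of the secondary silyl ether, with no other fluoride- or base-sensitive group present.

Step 8
Reactants: 18 (3E,5S,8E,12R)-5-ethenyl-5,9,12,13-tetramethyltetradeca-3,8,13-trien-2-ol
Product: 19 (3R,6E,10S,11E)-13-chloro-10-ethenyl-2,3,6,10-tetramethyltetradeca-1,6,11-triene (both C13 epimers)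
Conditions: NCS, PPh3, THF, −20 °C → rt; short silica plug, used at once
Reagents that add atoms: N-chlorosuccinimide O=C1CCC(=O)N1Cl
Why: Appel-type chlorination through the chlorophosphonium salt converts the secondary allylic alcohol to the chloride under neutral conditions that spare the acid-sensitive 1,1-disubstituted alkene, and epimer or SN2′-regioisomer content does not matter because step 15 is convergent.

Step 9
Reactants: 20 2-methylcyclohex-2-en-1-one
Product: 23 (3S)-2,2,3-trimethylcyclohexan-1-one, via aluminium enolate 21 (not isolated), via lithium aluminate enolate 22 (not isolated)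
Conditions: Me3Al (1.4 equiv), CuTC (2 mol%), chiral phosphoramidite (4 mol%), Et2O, −30 °C; then MeLi, THF/HMPA; MeI (5 equiv), −30 °C → rt
Reagents that add atoms: trimethylaluminium C[Al](C)C; iodomethane CI
Why: Cu/phosphoramidite-catalysed asymmetric conjugate addition of Me3Al to the 2-substituted enone sets C3 (S), and the regiodefined enolate, activated as its lithium aluminate, is C-methylated at C2 to give the gem-dimethyl group.

Step 10
Reactants: 23 (3S)-2,2,3-trimethylcyclohexan-1-one
Product: 24 N′-[(1E,3S)-2,2,3-trimethylcyclohexylidene]-2,4,6-tri(propan-2-yl)benzenesulfonohydrazide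
Conditions: TrisNHNH2 (1.05 equiv), conc. HCl (cat.), MeCN, rt
Reagents that add atoms: 2,4,6-tri(propan-2-yl)benzenesulfonohydrazide CC(C)c1cc(C(C)C)c(S(=O)(=O)NN)c(C(C)C)c1
Why: Acid-catalysed condensation gives the trisylhydrazone, which can be deprotonated only at C6 because C2 is quaternary.

Step 11
Reactants: 24 N′-[(1E,3S)-2,2,3-trimethylcyclohexylidene]-2,4,6-tri(propan-2-yl)benzenesulfonohydrazide
Product: 28 [(4S)-3,3,4-trimethylcyclohex-1-en-1-yl]methanol, via hydrazone dianion 25 (not isolated), via hydroxymethyl adduct 26 (not isolated), via vinyllithium 27 (not isolated)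
Conditions: n-BuLi (2.2 equiv), THF/TMEDA, −78 °C; monomeric CH2O (1.3 equiv), −78 → 0 °C; n-BuLi (2.5 equiv), −78 → 0 °C (N2 evolution); H2O
Reagents that add atoms: formaldehyde C=O
Why: Shapiro reaction with dianion trapping: the C,N-dianion is hydroxymethylated at C6, a further equivalent of base removes the remaining C6–H with loss of sulfinate and N2, and the vinyllithium is protonated on work-up, so the CH2OH-bearing alkene carbon ends remote from the gem-dimethyl group.

Step 12
Reactants: 28 [(4S)-3,3,4-trimethylcyclohex-1-en-1-yl]methanol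
Product: 30 ethyl 2-[(1S,3S)-2,2,3-trimethyl-6-methylidenecyclohexyl]acetate, via ketene acetal 29 (not isolated)
Conditions: MeC(OEt)3 (6 equiv), EtCO2H (0.1 equiv), 140 °C, EtOH distilled off
Reagents that add atoms: triethyl orthoacetate CCOC(C)(OCC)OCC
Why: Johnson–Claisen rearrangement delivers the C2 unit to the ring carbon next to the gem-dimethyl group by axial attack on the half-chair with the C4 methyl equatorial, anti to the pseudoaxial methyl, which is expected to give the 1,3-trans (1S,3S) ester and the exocyclic methylene in one step (any cis isomer is removed by chromatography).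

Step 13
Reactants: 30 ethyl 2-[(1S,3S)-2,2,3-trimethyl-6-methylidenecyclohexyl]acetate
Product: 31 2-[(1S,3S)-2,2,3-trimethyl-6-methylidenecyclohexyl]ethan-1-ol
Conditions: LiAlH4, Et2O, 0 °C; Fieser work-up
Reagents that add atoms: none
Why: LiAlH4 reduces the ester to the primary alcohol without touching the alkene or the stereocentres.

Step 14
Reactants: 31 2-[(1S,3S)-2,2,3-trimethyl-6-methylidenecyclohexyl]ethan-1-ol
Product: 32 (1S,3S)-1-(2-bromoethyl)-2,2,3-trimethyl-6-methylidenecyclohexane
Conditions: CBr4, PPh3, CH2Cl2, 0 °C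
Reagents that add atoms: carbon tetrabromide BrC(Br)(Br)Br
Why: Appel bromination of the primary alcohol under neutral conditions leaves the exocyclic alkene in place.

Step 15
Reactants: 32 (1S,3S)-1-(2-bromoethyl)-2,2,3-trimethyl-6-methylidenecyclohexane; 19 (3R,6E,10S,11E)-13-chloro-10-ethenyl-2,3,6,10-tetramethyltetradeca-1,6,11-triene
Product: 34 (1S,3S)-1-[(3S,4E,6S,9E,13R)-6-ethenyl-3,6,10,13,14-pentamethylpentadeca-4,9,14-trien-1-yl]-2,2,3-trimethyl-6-methylidenecyclohexane (CNP0293684.2), via alkylzinc bromide 33 (not isolated)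
Conditions: 32 (1.6 equiv), Zn powder, I2 (5 mol%), DMA, 70 °C; then 19, NiCl2·glyme (5 mol%), BnCH2-Pybox (5.5 mol%), NaCl (4 equiv), DMA/DMF 1:1, −10 °C, 24 h
Reagents that add atoms: none
Why: Ni/pybox-catalysed stereoconvergent Negishi coupling of a racemic secondary allylic chloride with a primary alkylzinc: a Ni(I) species abstracts chlorine to give the delocalised allyl radical (both epimers and any regioisomer of 19 converge), which is captured at nickel and coupled at the less hindered methyl-bearing terminus, so the chiral ligand sets C3 (S) and the E-alkene stays next to the quaternary carbon.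

**Compound list**
1 | (2E)-1-bromo-2-methylbut-2-ene | C/C=C(\C)CBr | starting material
2 | (4-bromobut-1-yn-1-yl)trimethylsilane | C[Si](C)(C)C#CCCBr | starting material
3 | [4-(trimethylsilyl)but-3-yn-1-yl]magnesium bromide (in situ) | C[Si](C)(C)C#CCC[Mg]Br | intermediate
4 | trimethyl[(5R)-5,6-dimethylhept-6-en-1-yn-1-yl]silane (in situ) | C[Si](C)(C)C#CCC[C@@H](C)C(=C)C | intermediate
5 | (3R)-2,3-dimethylhept-1-en-6-yne | C#CCC[C@@H](C)C(=C)C | intermediate
6 | dimethyl[(1E,5R)-2,5,6-trimethylhepta-1,6-dien-1-yl]alumane (in situ) | C[Al](C)/C=C(\C)CC[C@@H](C)C(=C)C | intermediate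
7 | (1E,5R)-1-iodo-2,5,6-trimethylhepta-1,6-diene | I/C=C(\C)CC[C@@H](C)C(=C)C | intermediate
8 | bromo[4-(trimethylsilyl)but-3-yn-1-yl]zinc (in situ) | C[Si](C)(C)C#CCC[Zn]Br | intermediate
9 | trimethyl[(5E,9R)-6,9,10-trimethylundeca-5,10-dien-1-yn-1-yl]silane (in situ) | C[Si](C)(C)C#CCC/C=C(\C)CC[C@@H](C)C(=C)C | intermediate
10 | (5E,9R)-6,9,10-trimethylundeca-5,10-dien-1-yne | C#CCC/C=C(\C)CC[C@@H](C)C(=C)C | intermediate
11 | dimethyl[(1E,5E,9R)-2,6,9,10-tetramethylundeca-1,5,10-trien-1-yl]alumane (in situ) | C[Al](C)/C=C(\C)CC/C=C(\C)CC[C@@H](C)C(=C)C | intermediate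
12 | lithium butyl(dimethyl)[(1E,5E,9R)-2,6,9,10-tetramethylundeca-1,5,10-trien-1-yl]aluminate (in situ) | [Li+].CCCC[Al-](C)(C)/C=C(\C)CC/C=C(\C)CC[C@@H](C)C(=C)C | intermediate
13 | (2E,6E,10R)-3,7,10,11-tetramethyldodeca-2,6,11-trien-1-ol | OC/C=C(\C)CC/C=C(\C)CC[C@@H](C)C(=C)C | intermediate
14 | diethyl (2E,6E,10R)-3,7,10,11-tetramethyldodeca-2,6,11-trien-1-yl phosphate | CCOP(=O)(OCC)OC/C=C(\C)CC/C=C(\C)CC[C@@H](C)C(=C)C | intermediate
15 | (±)-tert-butyl(but-3-yn-2-yloxy)dimethylsilane | C#CC(C)O[Si](C)(C)C(C)(C)C | starting material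
16 | [(1E)-3-{[tert-butyl(dimethyl)silyl]oxy}but-1-en-1-yl]bis(2-methylpropyl)alumane (in situ) | CC(C)C[Al](CC(C)C)/C=C/C(C)O[Si](C)(C)C(C)(C)C | intermediate
17 | tert-butyl{[(3E,5S,8E,12R)-5-ethenyl-5,9,12,13-tetramethyltetradeca-3,8,13-trien-2-yl]oxy}dimethylsilane (C2 epimers) | C=C[C@@](C)(/C=C/C(C)O[Si](C)(C)C(C)(C)C)CC/C=C(\C)CC[C@@H](C)C(=C)C | intermediate
18 | (3E,5S,8E,12R)-5-ethenyl-5,9,12,13-tetramethyltetradeca-3,8,13-trien-2-ol (C2 epimers) | C=C[C@@](C)(/C=C/C(C)O)CC/C=C(\C)CC[C@@H](C)C(=C)C | intermediate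
19 | (3R,6E,10S,11E)-13-chloro-10-ethenyl-2,3,6,10-tetramethyltetradeca-1,6,11-triene (C13 epimers) | C=C[C@@](C)(/C=C/C(C)Cl)CC/C=C(\C)CC[C@@H](C)C(=C)C | intermediate
20 | 2-methylcyclohex-2-en-1-one | CC1=CCCCC1=O | starting material
21 | {[(3S)-2,3-dimethylcyclohex-1-en-1-yl]oxy}(dimethyl)alumane (in situ) | C[Al](C)OC1=C(C)[C@@H](C)CCC1 | intermediate
22 | lithium {[(3S)-2,3-dimethylcyclohex-1-en-1-yl]oxy}(trimethyl)aluminate (in situ) | [Li+].C[Al-](C)(C)OC1=C(C)[C@@H](C)CCC1 | intermediate
23 | (3S)-2,2,3-trimethylcyclohexan-1-one | O=C1CCC[C@H](C)C1(C)C | intermediate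
24 | N′-[(1E,3S)-2,2,3-trimethylcyclohexylidene]-2,4,6-tri(propan-2-yl)benzenesulfonohydrazide | CC(C)c1cc(C(C)C)c(S(=O)(=O)N/N=C2\CCC[C@H](C)C2(C)C)c(C(C)C)c1 | intermediate
25 | dilithium C6,N-dianion of 24 (in situ) | [Li+].[Li+].CC(C)c1cc(C(C)C)c(S(=O)(=O)[N-]N=C2[CH-]CC[C@H](C)C2(C)C)c(C(C)C)c1 | intermediate
26 | dilithium salt of the 6-(hydroxymethyl) derivative of 24 (alkoxide and sulfonamide anion; in situ) | [Li+].[Li+].CC(C)c1cc(C(C)C)c(S(=O)(=O)[N-]N=C2C(C[O-])CC[C@H](C)C2(C)C)c(C(C)C)c1 | intermediate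
27 | lithium [(4S)-2-lithio-3,3,4-trimethylcyclohex-1-en-1-yl]methanolate (in situ) | [Li]OCC1=C([Li])C(C)(C)[C@@H](C)CC1 | intermediate
28 | [(4S)-3,3,4-trimethylcyclohex-1-en-1-yl]methanol | OCC1=CC(C)(C)[C@@H](C)CC1 | intermediate
29 | (4S)-1-{[(1-ethoxyethenyl)oxy]methyl}-3,3,4-trimethylcyclohex-1-ene (in situ) | CCOC(=C)OCC1=CC(C)(C)[C@@H](C)CC1 | intermediate
30 | ethyl 2-[(1S,3S)-2,2,3-trimethyl-6-methylidenecyclohexyl]acetate | CCOC(=O)C[C@H]1C(=C)CC[C@H](C)C1(C)C | intermediate
31 | 2-[(1S,3S)-2,2,3-trimethyl-6-methylidenecyclohexyl]ethan-1-ol | OCC[C@H]1C(=C)CC[C@H](C)C1(C)C | intermediate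
32 | (1S,3S)-1-(2-bromoethyl)-2,2,3-trimethyl-6-methylidenecyclohexane | BrCC[C@H]1C(=C)CC[C@H](C)C1(C)C | intermediate
33 | bromo{2-[(1S,3S)-2,2,3-trimethyl-6-methylidenecyclohexyl]ethyl}zinc (in situ) | Br[Zn]CC[C@H]1C(=C)CC[C@H](C)C1(C)C | intermediate
34 | (1S,3S)-1-[(3S,4E,6S,9E,13R)-6-ethenyl-3,6,10,13,14-pentamethylpentadeca-4,9,14-trien-1-yl]-2,2,3-trimethyl-6-methylidenecyclohexane | C=C[C@@](C)(/C=C/[C@@H](C)CC[C@H]1C(=C)CC[C@H](C)C1(C)C)CC/C=C(\C)CC[C@@H](C)C(=C)C | target

**Step count**
Total: 15 steps. Longest linear sequence: 9 steps (steps 1–8, then 15); the ring branch is 6 steps (9–14) before the union.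

**Three steps most likely to fail, with fallbacks**

Step 15 (Ni radical coupling on the full-size chloride). The risks are regiochemistry at the two allyl termini, catalyst control next to an existing quaternary centre, and 5-exo closure of the allyl radical onto the C8 alkene. The fallback sets out from bromide 32 (and phosphate 14) and comes back to the route at 34. The zinc reagent from 32 is coupled in the same Ni/pybox radical manifold with racemic N-benzyl-2-bromo-N-phenylpropanamide (NiCl2·glyme, i-Pr-Pybox, DMI/THF, 0 °C), the best-behaved electrophile class for this stereoconvergent coupling, to give (2S)-N-benzyl-2-methyl-N-phenyl-4-[(1S,3S)-2,2,3-trimethyl-6-methylidenecyclohexyl]butanamide F1. LiAlH4 then gives (2S)-2-methyl-4-[(1S,3S)-2,2,3-trimethyl-6-methylidenecyclohexyl]butan-1-ol F2, Dess–Martin periodinane gives (2S)-2-methyl-4-[(1S,3S)-2,2,3-trimethyl-6-methylidenecyclohexyl]butanal F3, and the Ohira–Bestmann reagent (K2CO3, MeOH, 0 °C) gives (1S,3S)-2,2,3-trimethyl-6-methylidene-1-[(3S)-3-methylpent-4-yn-1-yl]cyclohexane F4. DIBAL-H (hexanes, 55 °C) converts F4 into {(1E,3S)-3-methyl-5-[(1S,3S)-2,2,3-trimethyl-6-methylidenecyclohexyl]pent-1-en-1-yl}bis(2-methylpropyl)alumane F5, which replaces 16 in the Cu–NHC allylic substitution on 14 and gives 34 directly. The radical coupling still sets the methyl-bearing centre, but on a small substrate, and the fragment union moves to the copper step.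

Step 6 (Cu–NHC allylic substitution). The risks are competing alkyne metalation during hydroalumination of the propargylic silyl ether, transfer of an α-branched alkenyl group, and the enantiomer ratio with an all-alkyl phosphate. The fallback sets out from 14 and 15 and comes back at 18. DIBAL-H with 5 mol% Et3N metalates 15 instead of adding to it and gives [3-{[tert-butyl(dimethyl)silyl]oxy}but-1-yn-1-yl]bis(2-methylpropyl)alumane F6. Cu–NHC SN2′ substitution of 14 with it builds the quaternary centre as a propargylic one in tert-butyl{[(5S,8E,12R)-5-ethenyl-5,9,12,13-tetramethyltetradeca-8,13-dien-3-yn-2-yl]oxy}dimethylsilane F7. TBAF gives (5S,8E,12R)-5-ethenyl-5,9,12,13-tetramethyltetradeca-8,13-dien-3-yn-2-ol F8, and hydroxyl-directed trans-hydroalumination with Red-Al (THF, 0 °C) makes the E-alkene and returns 18.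

Step 11 (Shapiro hydroxymethylation). The risk is the last lithiation, which must remove a methine hydrogen next to an alkoxide. The fallback sets out from 23 and comes back at 28. Vilsmeier–Haack–Arnold formylation (POCl3, DMF, 60 °C), possible only at C6 of 23, gives (4S)-2-chloro-3,3,4-trimethylcyclohex-1-ene-1-carbaldehyde F9. Pd-catalysed formate reduction (Pd(OAc)2, PPh3, HCO2H, Et3N, DMF, 60 °C) removes the vinylic chlorine to give (4S)-3,3,4-trimethylcyclohex-1-ene-1-carbaldehyde F10, and Luche reduction (NaBH4, CeCl3, MeOH, 0 °C) gives 28.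

Further compounds
F1 | step 15 | (2S)-N-benzyl-2-methyl-N-phenyl-4-[(1S,3S)-2,2,3-trimethyl-6-methylidenecyclohexyl]butanamide | O=C(N(Cc1ccccc1)c1ccccc1)[C@@H](C)CC[C@H]1C(=C)CC[C@H](C)C1(C)C
F2 | step 15 | (2S)-2-methyl-4-[(1S,3S)-2,2,3-trimethyl-6-methylidenecyclohexyl]butan-1-ol | OC[C@@H](C)CC[C@H]1C(=C)CC[C@H](C)C1(C)C
F3 | step 15 | (2S)-2-methyl-4-[(1S,3S)-2,2,3-trimethyl-6-methylidenecyclohexyl]butanal | O=C[C@@H](C)CC[C@H]1C(=C)CC[C@H](C)C1(C)C
F4 | step 15 | (1S,3S)-2,2,3-trimethyl-6-methylidene-1-[(3S)-3-methylpent-4-yn-1-yl]cyclohexane | C#C[C@@H](C)CC[C@H]1C(=C)CC[C@H](C)C1(C)C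
F5 | step 15 | {(1E,3S)-3-methyl-5-[(1S,3S)-2,2,3-trimethyl-6-methylidenecyclohexyl]pent-1-en-1-yl}bis(2-methylpropyl)alumane | CC(C)C[Al](CC(C)C)/C=C/[C@@H](C)CC[C@H]1C(=C)CC[C@H](C)C1(C)C
F6 | step 6 | [3-{[tert-butyl(dimethyl)silyl]oxy}but-1-yn-1-yl]bis(2-methylpropyl)alumane | CC(C)C[Al](CC(C)C)C#CC(C)O[Si](C)(C)C(C)(C)C
F7 | step 6 | tert-butyl{[(5S,8E,12R)-5-ethenyl-5,9,12,13-tetramethyltetradeca-8,13-dien-3-yn-2-yl]oxy}dimethylsilane | C=C[C@@](C)(C#CC(C)O[Si](C)(C)C(C)(C)C)CC/C=C(\C)CC[C@@H](C)C(=C)C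
F8 | step 6 | (5S,8E,12R)-5-ethenyl-5,9,12,13-tetramethyltetradeca-8,13-dien-3-yn-2-ol | C=C[C@@](C)(C#CC(C)O)CC/C=C(\C)CC[C@@H](C)C(=C)C
F9 | step 11 | (4S)-2-chloro-3,3,4-trimethylcyclohex-1-ene-1-carbaldehyde | O=CC1=C(Cl)C(C)(C)[C@@H](C)CC1
F10 | step 11 | (4S)-3,3,4-trimethylcyclohex-1-ene-1-carbaldehyde | O=CC1=CC(C)(C)[C@@H](C)CC1
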